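**Plan**
1. First cut: C16–C17 of the 27-membered lactone ring (26 carbons plus the ring oxygen). This bond lies between unactivated methylenes far from the C1/O lactone group, so it is traced to a C16=C17 alkene and then to a sulfonyl bridge between the two carbons, i.e. a 28-membered α-chloro thialactone S,S-dioxide carrying chlorine on C16.
2. Second cut: the alkyl O–C27 ester bond of that 28-membered ring (thia-ring numbering: C16, S17, C18), giving an open-chain ω-bromo acid. Third cut: the S–C16 bond, giving a C16 aldehyde acid, a C10 bromo thiol and HCl.
3. Forward: the aldehyde acid and the bromo thiol are prepared (steps 1–3) and joined at sulfur as a regiodefined α-chloro sulfide, which is oxidised to the sulfone (step 4). Carboxylate O-alkylation closes the 28-membered ring (step 5), Ramberg–Bäcklund loss of SO2 contracts it to the 27-membered ring with C16=C17 (step 6), and hydrogenation finishes (step 7).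
4. Stereochemistry: the target has no stereocentre; the racemic CHCl centre and the alkene geometry are both erased on the way.

Key step: step 6

Remark on the chemistry: chlorine is fixed at C16 by building the α-chloro sulfide from an aldehyde and a thiol, because chlorination of a preformed 17-thia macrocycle could not distinguish its two α-methylenes. 16-Hydroxyhexadecanoic acid and 10-bromodec-1-ene are taken as catalogue chemicals.

Step 1
Reactants: 1 16-hydroxyhexadecanoic acid
Product: 2 16-oxohexadecanoic acid
Conditions: IBX (2 equiv), EtOAc, 75 °C; filter
Reagents that add atoms: none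
Why: Hypervalent-iodine oxidation with 2-iodoxybenzoic acid (IBX oxidation) takes the primary alcohol to the aldehyde without over-oxidation and tolerates the free carboxylic acid.

Step 2
Reactants: 3 10-bromodec-1-ene
Product: 4 S-(10-bromodecyl) ethanethioate
Conditions: AcSH (1.5 equiv), AIBN (5 mol%), toluene, 75 °C, argon
Reagents that add atoms: thioacetic acid, CC(=O)S
Why: Radical-chain thiol-ene addition of the thioacetyl sulfur to the terminal alkene is anti-Markovnikov and leaves the primary bromide untouched.

Step 3
Reactants: 4 S-(10-bromodecyl) ethanethioate
Product: 5 10-bromodecane-1-thiol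
Conditions: HCl (1.25 M in MeOH), degassed, 50 °C; used directly
Reagents that add atoms: none
Why: Acid-catalysed methanolysis of the thioester releases the neutral thiol, which under acidic conditions cannot displace the primary bromide as a thiolate would.

Step 4
Reactants: 2 16-oxohexadecanoic acid; 5 10-bromodecane-1-thiol
Product: 7 racemic 16-[(10-bromodecyl)sulfonyl]-16-chlorohexadecanoic acid, via alpha-chloro sulfide 6 (not isolated)
Conditions: dry HCl (g), anhydrous MgSO4, CH2Cl2, −20 to 0 °C; N2 purge, filter; then mCPBA (2.3 equiv), CH2Cl2, 0 °C to rt
Reagents that add atoms: hydrogen chloride, Cl; 3-chloroperoxybenzoic acid (mCPBA), OOC(=O)c1cccc(Cl)c1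
Why: Condensation of thiol and aldehyde to the hemithioacetal and its conversion by HCl through the thionium ion into the α-chloro sulfide places chlorine only on the former aldehyde carbon (C16), and peracid S-oxidation in the same flask fixes this labile intermediate as the stable α-chloro sulfone, whose racemic CHCl centre is destroyed in step 6.

Step 5
Reactants: 7 racemic 16-[(10-bromodecyl)sulfonyl]-16-chlorohexadecanoic acid
Product: 8 racemic 16-chloro-17-thia-27-heptacosanolide 17,17-dioxide
Conditions: Cs2CO3 (1.0 equiv), DMF, 40 °C, 7 added by syringe pump over about 12 h (final concentration about 2 mM), argon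
Reagents that add atoms: none
Why: Macrolactonisation by SN2 O-alkylation of the carboxylate formed with Cs2CO3 (28-exo-tet, the established Cs2CO3/DMF method for ω-halo acids) closes the ring at the primary bromide, while the secondary α-sulfonyl chloride is inert to SN2 attack and carbonate is too weak a base to start the extrusion.

Step 6
Reactants: 8 racemic 16-chloro-17-thia-27-heptacosanolide 17,17-dioxide
Product: 10 (E)-hexacos-16-en-26-olide, via trans-episulfone 9 (not isolated)
Conditions: KOtBu (3 equiv), THF (0.01 M), −20 °C to 0 °C; aq. NH4Cl quench
Reagents that add atoms: none
Why: This is a Ramberg–Bäcklund rearrangement of the kind known for the ring contraction of large cyclic α-halo sulfones, ester-bearing ones included: tert-butoxide removes a proton from the C18 methylene on the far side of the sulfonyl group and the carbanion displaces chloride from C16. This 1,3-substitution is a 3-exo-tet closure that gives the thiirane 1,1-dioxide and creates the C–C bond that becomes C16–C17 of the lactone, and base-mediated equilibration of the two ring carbons then leads to the trans-episulfone 9. Stereospecific cheletropic loss of SO2 from 9 leaves the C16=C17 alkene, so the 27-membered lactone ring arises by contraction of the existing 28-membered ring and no new macrocyclisation is needed. No stereocentre reaches the product, the episulfone carbons decide only the alkene geometry, the E isomer 10 is expected with this strong base, and incomplete E selectivity would be of no consequence because step 7 erases the geometry. The selectivity that matters is sulfone over lactone: a C2 enolate has no electrophile in reach and simply reprotonates, the hindered alkoxide is a poor acyl nucleophile at or below 0 °C and dilution keeps intermolecular Claisen condensation slow, whereas the α'-sulfonyl carbanion is consumed irreversibly by the neighbouring C–Cl bond.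

Step 7
Reactants: 10 (E)-hexacos-16-en-26-olide
Product: 11 26-hexacosanolide
Conditions: H2 (1 atm), 10% Pd/C, EtOAc, rt
Reagents that add atoms: none
Why: Heterogeneous catalytic hydrogenation saturates the isolated 1,2-disubstituted alkene whatever its geometry while the lactone is inert, and chromatography of 10 beforehand removes sulfur residues that could poison the catalyst.

**Compound list**
1 | 16-hydroxyhexadecanoic acid | OC(=O)CCCCCCCCCCCCCCCO | starting material
2 | 16-oxohexadecanoic acid | OC(=O)CCCCCCCCCCCCCCC=O | intermediate
3 | 10-bromodec-1-ene | C=CCCCCCCCCBr | starting material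
4 | S-(10-bromodecyl) ethanethioate | CC(=O)SCCCCCCCCCCBr | intermediate
5 | 10-bromodecane-1-thiol | SCCCCCCCCCCBr | intermediate
6 | racemic 16-[(10-bromodecyl)sulfanyl]-16-chlorohexadecanoic acid (α-chloro sulfide, not isolated) | OC(=O)CCCCCCCCCCCCCCC(Cl)SCCCCCCCCCCBr | intermediate
7 | racemic 16-[(10-bromodecyl)sulfonyl]-16-chlorohexadecanoic acid | OC(=O)CCCCCCCCCCCCCCC(Cl)S(=O)(=O)CCCCCCCCCCBr | intermediate
8 | racemic 16-chloro-17-thia-27-heptacosanolide 17,17-dioxide (13-chloro-1-oxa-12-thiacyclooctacosan-28-one 12,12-dioxide) | O=C1CCCCCCCCCCCCCCC(Cl)S(=O)(=O)CCCCCCCCCCO1 | intermediate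
9 | trans-16,17-epithio-26-hexacosanolide S,S-dioxide (trans-episulfone, racemic, one enantiomer drawn, not isolated) | O=C1CCCCCCCCCCCCCC[C@@H]2[C@@H](CCCCCCCCCO1)S2(=O)=O | intermediate
10 | (E)-hexacos-16-en-26-olide | O=C1CCCCCCCCCCCCCC/C=C/CCCCCCCCCO1 | intermediate
11 | 26-hexacosanolide (oxacycloheptacosan-2-one) | O=C1CCCCCCCCCCCCCCCCCCCCCCCCCO1 | target

Total step count: 7. Longest linear sequence: 6 steps (from 3 through steps 2 to 7); the branch from 1 joins at step 4.

**Steps most likely to fail, with fallbacks**

Step 6. The alkoxide may open the lactone by acyl attack, or the C2 enolate may condense intermolecularly, faster than the α'-sulfonyl carbanion closes onto the C–Cl bond. In the fallback the ring opening is accepted on purpose. Setting out from 8, excess KOH in aqueous dioxane at reflux saponifies the lactone. The open-chain carboxylate, now immune to acyl attack, then undergoes the classical aqueous Ramberg–Bäcklund reaction, which should favour the Z alkene, and acidification gives (Z)-26-hydroxyhexacos-16-enoic acid F1. Yamaguchi macrolactonisation (2,4,6-trichlorobenzoyl chloride, Et3N, THF; then slow addition to DMAP in toluene at reflux) closes the 27-membered ring to (Z)-hexacos-16-en-26-olide F2. Hydrogenation under the conditions of step 7 then comes back to the route at 11.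

Step 4. The hemithioacetal may take up a second thiol and end as the dithioacetal, or the α-chloro sulfide may be hydrolysed by the water of condensation or acylated by the carboxylic acid before it is oxidised. In the fallback the C16–S bond is made by addition to an alkyne, which forms no water and passes through no hemithioacetal. Setting out from 5, radical hydrothiolation of commercial hexadec-15-ynoic acid (used in excess; AIBN, toluene, 80 °C) gives the anti-Markovnikov vinyl sulfide (E)-16-[(10-bromodecyl)sulfanyl]hexadec-15-enoic acid F3, whose geometry is irrelevant. Dry HCl in CH2Cl2 at −20 °C then adds across the vinyl sulfide by protonation at C15 and chloride capture of the thionium ion at C16. This comes back to the route at 6, which is oxidised with mCPBA to 7 as in step 4.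

Step 5. Intermolecular O-alkylation to linear and cyclic oligoesters may outrun the 28-membered closure, or long exposure to carbonate may erode the α-chloro sulfone. In the fallback the ring is closed at the acyl carbon instead of the alkyl carbon. Setting out from 7, KOAc in AcOH at reflux exchanges the primary bromide for acetate to give 16-[(10-acetoxydecyl)sulfonyl]-16-chlorohexadecanoic acid F4. Acid hydrolysis (2 M HCl, aqueous dioxane, 80 °C) then gives 16-chloro-16-[(10-hydroxydecyl)sulfonyl]hexadecanoic acid F5. Shiina macrolactonisation (2-methyl-6-nitrobenzoic anhydride, DMAP, Et3N, CH2Cl2, rt, slow addition) comes back to the route at 8.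

**Further compounds**
F1 | step 6 | (Z)-26-hydroxyhexacos-16-enoic acid | OC(=O)CCCCCCCCCCCCCC/C=C\CCCCCCCCCO
F2 | step 6 | (Z)-hexacos-16-en-26-olide | O=C1CCCCCCCCCCCCCC/C=C\CCCCCCCCCO1
F3 | step 4 | (E)-16-[(10-bromodecyl)sulfanyl]hexadec-15-enoic acid | OC(=O)CCCCCCCCCCCCC/C=C/SCCCCCCCCCCBr
F4 | step 5 | racemic 16-[(10-acetoxydecyl)sulfonyl]-16-chlorohexadecanoic acid | OC(=O)CCCCCCCCCCCCCCC(Cl)S(=O)(=O)CCCCCCCCCCOC(C)=O
F5 | step 5 | racemic 16-chloro-16-[(10-hydroxydecyl)sulfonyl]hexadecanoic acid | OC(=O)CCCCCCCCCCCCCCC(Cl)S(=O)(=O)CCCCCCCCCCO
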